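At early times such as 12 s, far shorter than the first reading of the runs at 2.00 h, I expect the flask still to hold its two conformers about as charged, which makes the ratio there a ratio of two rates. I can't read that ratio from the runs, so I leave it open.

| flask | starting material | other conformer | catalyst | remark | time |
|---|---|---|---|---|---|
| green | 0.28 M | 0.20 M | 0.10 mM | run made earlier |  |
| amber | 0.44 M | 0.20 M | 0.10 mM | run made earlier |  |
| teal | 0.20 M | 0.30 M | 0.10 mM | run made earlier |  |
| flask | 0.20 M | 0.200 M | 0.10 mM |  | 30 h |

| run | time / h | target / % | isomer of the product / % | starting material / % |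
|---|---|---|---|---|
| green | 2.00 | 52.2 | 45.6 | 0.7 |
| green | 3.00 | 54.4 | 45.0 | 0.4 |
| green | 4.00 | 53.0 | 45.6 | 0 |
| green | 6.00 | 53.4 | 43.7 | 0 |
| green | 10.0 | 54.1 | 45.6 | 0 |
| green | 15.0 | 55.0 | 45.3 | 0 |
| green | 25.0 | 53.7 | 45.7 | 0.4 |
| amber | 2.00 | 62.9 | 36.2 | 1.6 |
| amber | 3.00 | 64.3 | 35.9 | 0 |
| amber | 4.00 | 63.0 | 36.7 | 0.6 |
| amber | 6.00 | 62.9 | 38.7 | 0.6 |
| amber | 10.0 | 61.8 | 37.7 | 0 |
| amber | 15.0 | 64.4 | 35.7 | 0 |
| amber | 25.0 | 61.6 | 37.6 | 0 |
| teal | 2.00 | 35.9 | 60.4 | 0 |
| teal | 6.00 | 36.9 | 65.6 | 0 |
| teal | 12.0 | 39.7 | 63.4 | 0 |
| teal | 15.0 | 38.0 | 62.4 | 0 |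
| teal | 25.0 | 37.7 | 62.0 | 0 |

(readings scatter by 1 percentage point)

- ratio of target to isomer of the product at 12 s
- ratio of target to isomer of the product at 30 h

I read the target column against the charges. Within each run it shows no trend from the first reading to the last beyond the scatter of 1 percentage point, which I read as kinetic control over these times. Across the runs it differs, so I look for what stays. I turn each run's mean into a concentration and divide by the charged [starting material]. Green gives 0.920, amber 0.916 and teal 0.941, close to one another.

So I freeze their mean, 0.926, and call it the retention: plateau [target] over charged [starting material], with 0.10 mM of catalyst in every run and in the flask. For the flask this puts target at 46.3% of the total charge. I let the isomer of the product take the rest, so my ratio at 30 h is 0.862.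

The forecast says 0.9 at 12 s and 0.86 at 30 h, holding that “each conformer largely keeps its own channel”.

The flask gives 0.280 at 12 s and 0.863 at 30 h, with target at 46.2% of the charge at the end.

    starting material ⇌ other conformer (K = 1.50, k = 0.220 /h)
    starting material + catalyst → catalyst + target (k = 23000 /M/h)
    catalyst + other conformer → catalyst + isomer of the product (k = 83000 /M/h)
    target → over-reaction product (k = 2.30 × 10⁻⁴ /h)

In this flask at 0.0917 h, the catalyst step uses starting material at 10 times the forward rate of its step to other conformer. For the neighbour charged with 0.50 M of starting material, the retention gives a ratio of 1.95 at 30 h, and that flask gives 1.91.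

The earlier runs and the new flask are simulated for substances that don't exist, noise included.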